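**Plan**

1. Numbering used: pyrrole C1/C2/C3/N4/C9a, azepine C5–C9, C10 (CHEt), C11 (CH–O), C12, C13 (CHMe), C14 (C=O); pendant lactone C18 (CH–O), C19, C20 (CHMe), C21 (C=O).
2. Cuts, last to first: C3–C18 together with the C18–O–C21 lactone bond; C13–CH3; C1–C12; C12=C13 and C8=C9 (two ring-closing metatheses); C9=CH2; C9–C9a; C10–C11.
3. The C3–C18 event rests on two features: C3–H is the only α C–H of the N,2,3-trisubstituted pyrrole ring, so it can be borylated selectively, and C18 is the carbinol carbon of a γ-lactone. An aryl-copper addition to a 4-oxo-acyl oxazolidinone followed by O-acyl transfer therefore forms the bond, the stereocentre and the lactone ring in one operation.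
4. Forward: acyclic C9–C12 chain (syn aldol) → 2-acyl-3-bromopyrrole → azepine ring → butenolide ring → cyclohexene ring by aryl-radical conjugate addition (the C1 bromine leaves here) → C13 methylation → C3 borylation → union with the C18–C21 aldehyde.
5. Stereochemistry: C10/C11 from the (R)-benzyloxazolidinone boron aldol; C12 by tether-enforced cis ring closure; C13 by convex-face alkylation; C20 by auxiliary-controlled allylation; C18 by the chiral copper–bisphosphine catalyst.

Key step: step 17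

Assumption: (R)-DTBM-SEGPHOS is written as the ligand antipode that delivers 18R; should the sense of induction be the opposite, the (S)-ligand is used and nothing else changes.

**Route**

Step 1
Reactants: 1 (4R)-4-benzyl-1,3-oxazolidin-2-one; 2 butanoyl chloride
Product: 3 (4R)-4-benzyl-3-butanoyl-1,3-oxazolidin-2-one
Conditions: Et3N, DMAP (cat.), CH2Cl2, 0 °C → rt
Reagents that add atoms: none
Why: DMAP-catalysed N-acylation of the oxazolidinone should give the imide without touching the stereocentre.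

Step 2
Reactants: 3 (4R)-4-benzyl-3-butanoyl-1,3-oxazolidin-2-one; 4 prop-2-enal
Product: 6 (4R)-4-benzyl-3-[(2R,3S)-2-ethyl-3-hydroxypent-4-enoyl]-1,3-oxazolidin-2-one, via Z-dibutylboron enolate 5 (not isolated)
Conditions: Bu2BOTf, Et3N, CH2Cl2, 0 °C; 4, −78 → 0 °C; then pH 7 buffer, MeOH, 30% H2O2, 0 °C
Reagents that add atoms: none
Why: Evans boron aldol reaction, in which the Z-enolate reacts through a chair Zimmerman–Traxler transition state on the face away from the benzyl group and should set C10 and C11 syn as (2R,3S).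

Step 3
Reactants: 6 (4R)-4-benzyl-3-[(2R,3S)-2-ethyl-3-hydroxypent-4-enoyl]-1,3-oxazolidin-2-one
Product: 7 (2R,3S)-2-ethyl-3-hydroxy-N-methoxy-N-methylpent-4-enamide
Conditions: MeNHOMe·HCl, AlMe3, CH2Cl2, −15 → 0 °C; aq. HCl work-up
Reagents that add atoms: N,O-dimethylhydroxylamine hydrochloride, CNOC.Cl
Why: Aluminium-amide transamidation (Weinreb amide formation), assisted by the free β-hydroxyl, should cleave the auxiliary without epimerising C10.

Step 4
Reactants: 7 (2R,3S)-2-ethyl-3-hydroxy-N-methoxy-N-methylpent-4-enamide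
Product: 8 (2R,3S)-3-[(tert-butyldimethylsilyl)oxy]-2-ethyl-N-methoxy-N-methylpent-4-enamide
Conditions: TBSOTf, 2,6-lutidine, CH2Cl2, −78 → 0 °C
Reagents that add atoms: tert-butyldimethylsilyl trifluoromethanesulfonate, CC(C)(C)[Si](C)(C)OS(=O)(=O)C(F)(F)F
Why: Silyl ether formation protects the C11 hydroxyl against the organolithium and the titanium carbene that follow.

Step 5
Reactants: 9 3-bromo-1-(triisopropylsilyl)-1H-pyrrole; 10 5-bromopent-1-ene
Product: 12 3-bromo-1-(pent-4-en-1-yl)-1H-pyrrole, via caesium 3-bromopyrrolide 11 (not isolated)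
Conditions: CsF (2 equiv), DMF, rt → 50 °C
Reagents that add atoms: none
Why: Fluoride-induced N-desilylation releases the unstable 3-bromopyrrole as its caesium salt, which should undergo SN2 N-alkylation in the same flask.

Step 6
Reactants: 12 3-bromo-1-(pent-4-en-1-yl)-1H-pyrrole; 8 (2R,3S)-3-[(tert-butyldimethylsilyl)oxy]-2-ethyl-N-methoxy-N-methylpent-4-enamide
Product: 14 (2R,3S)-1-[3-bromo-1-(pent-4-en-1-yl)-1H-pyrrol-2-yl]-3-[(tert-butyldimethylsilyl)oxy]-2-ethylpent-4-en-1-one, via 2-lithio-3-bromopyrrole 13 (not isolated)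
Conditions: LDA (1.1 equiv), THF, −78 °C; then 8, −78 → −30 °C; H2O
Reagents that add atoms: none
Why: Bromine-directed ortho-lithiation at the pyrrole α-carbon next to C–Br (an amide base avoids Br/Li exchange) followed by Weinreb ketone synthesis, in which the chelated tetrahedral adduct should prevent over-addition and epimerisation of C10.

Step 7
Reactants: 14 (2R,3S)-1-[3-bromo-1-(pent-4-en-1-yl)-1H-pyrrol-2-yl]-3-[(tert-butyldimethylsilyl)oxy]-2-ethylpent-4-en-1-one
Product: 15 3-bromo-2-[(3S,4S)-4-[(tert-butyldimethylsilyl)oxy]-3-ethylhexa-1,5-dien-2-yl]-1-(pent-4-en-1-yl)-1H-pyrrole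
Conditions: Cp2TiMe2, toluene, 65 °C, dark
Reagents that add atoms: bis(cyclopentadienyl)dimethyltitanium (Petasis reagent), C[Ti](C)(C1C=CC=C1)C1C=CC=C1
Why: Petasis methylenation through the non-basic titanocene methylidene should convert the hindered, enolisable aryl ketone into the 1,1-disubstituted alkene without epimerising C10 or eliminating the β-silyloxy group.

Step 8
Reactants: 15 3-bromo-2-[(3S,4S)-4-[(tert-butyldimethylsilyl)oxy]-3-ethylhexa-1,5-dien-2-yl]-1-(pent-4-en-1-yl)-1H-pyrrole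
Product: 16 1-bromo-9-[(3S,4S)-4-[(tert-butyldimethylsilyl)oxy]hex-5-en-3-yl]-6,7-dihydro-5H-pyrrolo[1,2-a]azepine
Conditions: Hoveyda–Grubbs II (10 mol%), toluene (5 mM), 80 °C
Reagents that add atoms: none
Why: Ring-closing metathesis between the N-pentenyl chain and the 2-pyrrolyl alkene should close the seven-membered ring and fix the double bond at C8=C9, since the allylic vinyl group could only form a four- or ten-membered ring.

Step 9
Reactants: 16 1-bromo-9-[(3S,4S)-4-[(tert-butyldimethylsilyl)oxy]hex-5-en-3-yl]-6,7-dihydro-5H-pyrrolo[1,2-a]azepine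
Product: 17 (3S,4S)-4-(1-bromo-6,7-dihydro-5H-pyrrolo[1,2-a]azepin-9-yl)hex-1-en-3-ol
Conditions: TBAF, THF, 0 °C → rt
Reagents that add atoms: none
Why: Fluoride desilylation frees the C11 hydroxyl under non-acidic conditions that the 2-vinylpyrrole should tolerate.

Step 10
Reactants: 17 (3S,4S)-4-(1-bromo-6,7-dihydro-5H-pyrrolo[1,2-a]azepin-9-yl)hex-1-en-3-ol; 18 prop-2-enoyl chloride
Product: 19 (3S,4S)-4-(1-bromo-6,7-dihydro-5H-pyrrolo[1,2-a]azepin-9-yl)hex-1-en-3-yl prop-2-enoate
Conditions: Et3N, DMAP (cat.), CH2Cl2, −20 → 0 °C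
Reagents that add atoms: none
Why: O-acylation of the secondary allylic alcohol gives the allyl acrylate needed for butenolide closure.

Step 11
Reactants: 19 (3S,4S)-4-(1-bromo-6,7-dihydro-5H-pyrrolo[1,2-a]azepin-9-yl)hex-1-en-3-yl prop-2-enoate
Product: 20 (5S)-5-[(1S)-1-(1-bromo-6,7-dihydro-5H-pyrrolo[1,2-a]azepin-9-yl)propyl]furan-2(5H)-one
Conditions: Grubbs II (10 mol%), CH2Cl2 (5 mM), 40 °C
Reagents that add atoms: none
Why: Ring-closing metathesis of the acrylate with the neighbouring vinyl group should give the butenolide with C11 unchanged, the trisubstituted C8=C9 alkene being inert.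

Step 12
Reactants: 20 (5S)-5-[(1S)-1-(1-bromo-6,7-dihydro-5H-pyrrolo[1,2-a]azepin-9-yl)propyl]furan-2(5H)-one
Product: 21 tetracyclic lactone (10S,11R,12S; 13-desmethyl core)
Conditions: Bu3SnH (1.3 equiv, syringe pump), AIBN (cat.), toluene (5 mM), 90 °C
Reagents that add atoms: none
Why: Tin hydride-mediated 6-exo-trig cyclisation of the pyrrol-3-yl σ-radical onto the butenolide β-carbon (radical conjugate addition); the C9–C10–C11 tether lets C1 reach only the lactone face that carries C10, which should set C12 with a cis ring fusion.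

Step 13
Reactants: 21 tetracyclic lactone (10S,11R,12S; 13-desmethyl core)
Product: 23 tetracyclic pyrrole core (10S,11R,12S,13R; C3–H), via lithium enolate 22 (not isolated)
Conditions: LDA, THF, −78 °C; MeI, −78 °C
Reagents that add atoms: iodomethane, CI
Why: Enolate alkylation of the cis-fused γ-lactone on its convex face, anti to the C12–C1 bond, should place the C13 methyl trans to C1 as in the target.

Step 14
Reactants: 23 tetracyclic pyrrole core (10S,11R,12S,13R; C3–H)
Product: 24 C3-pinacolboronate of the tetracyclic core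
Conditions: [Ir(OMe)(cod)]2 (1.5 mol%), dtbpy (3 mol%), B2pin2 (1.0 equiv), THF, 50 °C
Reagents that add atoms: bis(pinacolato)diboron, CC1(C)OB(OC1(C)C)B1OC(C)(C)C(C)(C)O1
Why: Iridium-catalysed aromatic C–H borylation should select C3–H, the only α C–H of the pyrrole and less hindered than C2–H beside the ring fusion, and leave the lactone and the alkene untouched.

Step 15
Reactants: 25 (4S)-4-benzyl-3-propanoyl-1,3-oxazolidin-2-one; 26 3-iodoprop-1-ene
Product: 28 (4S)-4-benzyl-3-[(2R)-2-methylpent-4-enoyl]-1,3-oxazolidin-2-one, via sodium Z-enolate 27 (not isolated)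
Conditions: NaHMDS, THF, −78 °C; 26, −78 → −45 °C
Reagents that add atoms: none
Why: Evans asymmetric alkylation, in which the chelated Z-enolate is allylated on the face away from the benzyl group, should set the (R)-methyl stereocentre that becomes C20.

Step 16
Reactants: 28 (4S)-4-benzyl-3-[(2R)-2-methylpent-4-enoyl]-1,3-oxazolidin-2-one
Product: 30 (4S)-4-benzyl-3-[(2R)-2-methyl-4-oxobutanoyl]-1,3-oxazolidin-2-one, via ozonide 29 (not isolated)
Conditions: O3, CH2Cl2, −78 °C; then PPh3, −78 °C → rt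
Reagents that add atoms: ozone, [O-][O+]=O
Why: Ozonolysis with reductive work-up cleaves the terminal alkene to the aldehyde (the future C18) without touching C20.

Step 17
Reactants: 24 C3-pinacolboronate of the tetracyclic core; 30 (4S)-4-benzyl-3-[(2R)-2-methyl-4-oxobutanoyl]-1,3-oxazolidin-2-one
Product: 32 CNP0324368.1 (target; 10S,11R,12S,13R,18R,20R), via hydroxy imide 31 (not isolated)
Conditions: CuF(PPh3)3·2EtOH (10 mol%), (R)-DTBM-SEGPHOS (12 mol%), DMF, 40 °C; then Et3N, DMAP (cat.), rt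
Reagents that add atoms: none
Why: Fluoride-assisted transmetalation moves the pyrrol-2-yl group from boron to the bisphosphine–copper(I) centre, and this aryl-copper adds to the aldehyde of 30 inside the chiral pocket; the resulting alkoxide (31 after protonation) then attacks the exocyclic imide carbonyl and expels the oxazolidinone. The closest known reaction type is the copper(I) fluoride–bisphosphine-catalysed enantioselective 1,2-addition of aryl and alkenyl boronates to aldehydes, joined to the familiar lactonisation of γ-hydroxy N-acyl oxazolidinones. One ring is closed, the γ-lactone, by 5-exo-trig O-acylation (addition–elimination at the imide C=O). The new stereocentre C18 is set by the ligand, which selects the aldehyde face; C20 is already fixed in 30 and, lying 1,3 to the aldehyde carbon, should exert only a weak bias, so the 18R,20R (cis) lactone is expected. The step needs site selectivity (secured because the new bond can form only at the carbon that carried boron), chemoselectivity for the aldehyde over the imide and the lactone carbonyls (soft aryl-copper at 40 °C) and survival of the acid-labile pyrrolyl C18–O bond and the C8=C9 alkene (neutral to mildly basic medium throughout).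

**Compound list**

1 | (4R)-4-benzyl-1,3-oxazolidin-2-one | O=C1N[C@H](Cc2ccccc2)CO1 | starting material
2 | butanoyl chloride | CCCC(Cl)=O | starting material
3 | (4R)-4-benzyl-3-butanoyl-1,3-oxazolidin-2-one | CCCC(=O)N1[C@H](Cc2ccccc2)COC1=O | intermediate
4 | prop-2-enal (acrolein) | C=CC=O | starting material
5 | (4R)-4-benzyl-3-[(1Z)-1-(dibutylboranyloxy)but-1-en-1-yl]-1,3-oxazolidin-2-one | CC/C=C(\OB(CCCC)CCCC)N1[C@H](Cc2ccccc2)COC1=O | intermediate
6 | (4R)-4-benzyl-3-[(2R,3S)-2-ethyl-3-hydroxypent-4-enoyl]-1,3-oxazolidin-2-one | CC[C@H]([C@@H](O)C=C)C(=O)N1[C@H](Cc2ccccc2)COC1=O | intermediate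
7 | (2R,3S)-2-ethyl-3-hydroxy-N-methoxy-N-methylpent-4-enamide | CC[C@H]([C@@H](O)C=C)C(=O)N(C)OC | intermediate
8 | (2R,3S)-3-[(tert-butyldimethylsilyl)oxy]-2-ethyl-N-methoxy-N-methylpent-4-enamide | CC[C@H]([C@@H](O[Si](C)(C)C(C)(C)C)C=C)C(=O)N(C)OC | intermediate
9 | 3-bromo-1-(triisopropylsilyl)-1H-pyrrole | CC(C)[Si](C(C)C)(C(C)C)n1ccc(Br)c1 | starting material
10 | 5-bromopent-1-ene | C=CCCCBr | starting material
11 | caesium 3-bromopyrrol-1-ide | [Cs+].Brc1cc[n-]c1 | intermediate
12 | 3-bromo-1-(pent-4-en-1-yl)-1H-pyrrole | C=CCCCn1ccc(Br)c1 | intermediate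
13 | [3-bromo-1-(pent-4-en-1-yl)-1H-pyrrol-2-yl]lithium | [Li]c1c(Br)ccn1CCCC=C | intermediate
14 | (2R,3S)-1-[3-bromo-1-(pent-4-en-1-yl)-1H-pyrrol-2-yl]-3-[(tert-butyldimethylsilyl)oxy]-2-ethylpent-4-en-1-one | CC[C@H]([C@@H](O[Si](C)(C)C(C)(C)C)C=C)C(=O)c1c(Br)ccn1CCCC=C | intermediate
15 | 3-bromo-2-[(3S,4S)-4-[(tert-butyldimethylsilyl)oxy]-3-ethylhexa-1,5-dien-2-yl]-1-(pent-4-en-1-yl)-1H-pyrrole | CC[C@H]([C@@H](O[Si](C)(C)C(C)(C)C)C=C)C(=C)c1c(Br)ccn1CCCC=C | intermediate
16 | 1-bromo-9-[(3S,4S)-4-[(tert-butyldimethylsilyl)oxy]hex-5-en-3-yl]-6,7-dihydro-5H-pyrrolo[1,2-a]azepine | CC[C@H]([C@@H](O[Si](C)(C)C(C)(C)C)C=C)C1=CCCCn2ccc(Br)c12 | intermediate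
17 | (3S,4S)-4-(1-bromo-6,7-dihydro-5H-pyrrolo[1,2-a]azepin-9-yl)hex-1-en-3-ol | CC[C@H]([C@@H](O)C=C)C1=CCCCn2ccc(Br)c12 | intermediate
18 | prop-2-enoyl chloride (acryloyl chloride) | C=CC(Cl)=O | starting material
19 | (3S,4S)-4-(1-bromo-6,7-dihydro-5H-pyrrolo[1,2-a]azepin-9-yl)hex-1-en-3-yl prop-2-enoate | CC[C@H]([C@@H](OC(=O)C=C)C=C)C1=CCCCn2ccc(Br)c12 | intermediate
20 | (5S)-5-[(1S)-1-(1-bromo-6,7-dihydro-5H-pyrrolo[1,2-a]azepin-9-yl)propyl]furan-2(5H)-one | CC[C@H]([C@H]1OC(=O)C=C1)C1=CCCCn2ccc(Br)c12 | intermediate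
21 | tetracyclic lactone (10S,11R,12S; 13-desmethyl core): 6,7-dihydro-5H-pyrrolo[1,2-a]azepine whose C9 and C1 are bridged by C10H(Et)–C11H–C12H to a cyclohexene ring, with a γ-butyrolactone (C11–O–C14(=O)–C13H2–C12) cis-fused across C11–C12 | CC[C@H]1C2=CCCCn3ccc(c32)[C@H]2[C@@H]1OC(=O)C2 | intermediate
22 | lithium enolate of 21 (C13=C14–OLi; 10S,11R,12S) | CC[C@H]1C2=CCCCn3ccc(c32)[C@H]2[C@@H]1OC(O[Li])=C2 | intermediate
23 | tetracyclic pyrrole core (10S,11R,12S,13R): 21 with a methyl on C13 trans to C1; C3–H free | CC[C@H]1C2=CCCCn3ccc(c32)[C@H]2[C@@H]1OC(=O)[C@@H]2C | intermediate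
24 | C3-(4,4,5,5-tetramethyl-1,3,2-dioxaborolan-2-yl) derivative of 23 | CC[C@H]1C2=CCCCn3c(B4OC(C)(C)C(C)(C)O4)cc(c32)[C@H]2[C@@H]1OC(=O)[C@@H]2C | intermediate
25 | (4S)-4-benzyl-3-propanoyl-1,3-oxazolidin-2-one | CCC(=O)N1[C@@H](Cc2ccccc2)COC1=O | starting material
26 | 3-iodoprop-1-ene (allyl iodide) | C=CCI | starting material
27 | sodium (Z)-enolate of 25 | C/C=C(\[O-])N1[C@@H](Cc2ccccc2)COC1=O.[Na+] | intermediate
28 | (4S)-4-benzyl-3-[(2R)-2-methylpent-4-enoyl]-1,3-oxazolidin-2-one | C=CC[C@@H](C)C(=O)N1[C@@H](Cc2ccccc2)COC1=O | intermediate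
29 | (4S)-4-benzyl-3-[(2R)-2-methyl-3-(1,2,4-trioxolan-3-yl)propanoyl]-1,3-oxazolidin-2-one (ozonide) | C1(OOCO1)C[C@@H](C)C(=O)N1[C@@H](Cc2ccccc2)COC1=O | intermediate
30 | (4S)-4-benzyl-3-[(2R)-2-methyl-4-oxobutanoyl]-1,3-oxazolidin-2-one | O=CC[C@@H](C)C(=O)N1[C@@H](Cc2ccccc2)COC1=O | intermediate
31 | (4S)-4-benzyl-3-[(2R,4R)-4-hydroxy-2-methyl-4-(core-C3-yl)butanoyl]-1,3-oxazolidin-2-one (core = 23 bonded through C3) | CC[C@H]1C2=CCCCn3c([C@H](O)C[C@@H](C)C(=O)N4[C@@H](Cc5ccccc5)COC4=O)cc(c32)[C@H]2[C@@H]1OC(=O)[C@@H]2C | intermediate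
32 | CNP0324368.1: 23 carrying at C3 a (2R,4R)-4-methyl-5-oxooxolan-2-yl group (18R,20R; cis lactone) | CC[C@H]1C2=CCCCn3c([C@H]4C[C@@H](C)C(=O)O4)cc(c32)[C@H]2[C@@H]1OC(=O)[C@@H]2C | target

**Count and risks**

Total step count: 17. Longest linear sequence: 14 (steps 1–4, 6–14, 17).

Step 17. What may go wrong: protodeboronation of the electron-rich pyrrol-2-yl boronate may outrun transmetalation to copper, and facial control at the aldehyde may be incomplete, giving the C18 epimer. The fallback sets out from 30 and 24 and returns to the route at 31. Pinnick oxidation of 30 (NaClO2, NaH2PO4, 2-methylbut-2-ene) should give (3R)-4-[(4S)-4-benzyl-2-oxo-1,3-oxazolidin-3-yl]-3-methyl-4-oxobutanoic acid F1, and oxalyl chloride with catalytic DMF its acid chloride, (3R)-4-[(4S)-4-benzyl-2-oxo-1,3-oxazolidin-3-yl]-3-methyl-4-oxobutanoyl chloride F2. Anhydrous Suzuki–Miyaura acylation of 24 with F2 (Pd(PPh3)4, K3PO4, toluene) should give the C3 γ-keto imide F3. Corey–Bakshi–Shibata reduction with catecholborane, the catalyst antipode chosen for the 18R carbinol, then gives 31, which lactonises to 32 as in step 17.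

Step 8. What may go wrong: ring closure onto the hindered 1,1-disubstituted olefin may be slow, leaving time for intermolecular metathesis of the terminal alkenes or ruthenium-hydride isomerisation of the double bonds. The fallback sets out from 9 and 8 and returns at 16. Caesium fluoride-mediated N-alkylation of 9 with commercial 2-(3-chloropropyl)-1,3-dioxolane (NaI cat.) should give 3-bromo-1-[3-(1,3-dioxolan-2-yl)propyl]-1H-pyrrole F4. Lithiation and acylation with 8 as in step 6 gives (2R,3S)-1-{3-bromo-1-[3-(1,3-dioxolan-2-yl)propyl]-1H-pyrrol-2-yl}-3-[(tert-butyldimethylsilyl)oxy]-2-ethylpent-4-en-1-one F5, and acetal hydrolysis (PPTS, wet acetone) gives 4-{3-bromo-2-[(2R,3S)-3-[(tert-butyldimethylsilyl)oxy]-2-ethylpent-4-enoyl]-1H-pyrrol-1-yl}butanal F6. Intramolecular McMurry coupling of the ketone with the aldehyde (TiCl3(DME)1.5, Zn–Cu, DME, reflux, slow addition) forms C8=C9 directly and gives 16, so steps 5–8 are replaced.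

Step 12. What may go wrong: hydrogen-atom transfer to the pyrrolyl radical before ring closure (simple debromination) or 1,5-hydrogen abstraction from C11–H may compete with cyclisation. The fallback sets out from 20 and returns at 21 without a new compound. A palladium-catalysed intramolecular reductive Heck reaction (Pd(OAc)2, PPh3, HCO2Na, DMF, 80 °C) replaces the radical by syn carbopalladation of the butenolide from the tethered face. The resulting C13 palladium enolate has no syn β-hydrogen and is reduced by formate.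

**Further compounds**

F1 | step 17 | (3R)-4-[(4S)-4-benzyl-2-oxo-1,3-oxazolidin-3-yl]-3-methyl-4-oxobutanoic acid | OC(=O)C[C@@H](C)C(=O)N1[C@@H](Cc2ccccc2)COC1=O
F2 | step 17 | (3R)-4-[(4S)-4-benzyl-2-oxo-1,3-oxazolidin-3-yl]-3-methyl-4-oxobutanoyl chloride | ClC(=O)C[C@@H](C)C(=O)N1[C@@H](Cc2ccccc2)COC1=O
F3 | step 17 | (4S)-4-benzyl-3-[(2R)-2-methyl-4-oxo-4-(core-C3-yl)butanoyl]-1,3-oxazolidin-2-one (core = 23 bonded through C3) | CC[C@H]1C2=CCCCn3c(C(=O)C[C@@H](C)C(=O)N4[C@@H](Cc5ccccc5)COC4=O)cc(c32)[C@H]2[C@@H]1OC(=O)[C@@H]2C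
F4 | step 8 | 3-bromo-1-[3-(1,3-dioxolan-2-yl)propyl]-1H-pyrrole | Brc1ccn(CCCC2OCCO2)c1
F5 | step 8 | (2R,3S)-1-{3-bromo-1-[3-(1,3-dioxolan-2-yl)propyl]-1H-pyrrol-2-yl}-3-[(tert-butyldimethylsilyl)oxy]-2-ethylpent-4-en-1-one | CC[C@H]([C@@H](O[Si](C)(C)C(C)(C)C)C=C)C(=O)c1c(Br)ccn1CCCC1OCCO1
F6 | step 8 | 4-{3-bromo-2-[(2R,3S)-3-[(tert-butyldimethylsilyl)oxy]-2-ethylpent-4-enoyl]-1H-pyrrol-1-yl}butanal | CC[C@H]([C@@H](O[Si](C)(C)C(C)(C)C)C=C)C(=O)c1c(Br)ccn1CCCC=O
F0 | step 12 | none | none
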